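Four vessels took the same charge, and I asked which held the most open intermediate at the outlet or at the end.

in all of them: starting material 2.0 mM; protic impurity 0.400 mM
- beta: fresh partner 0.900 equiv (fed, over 2.50 s); coupling partner 1.10 equiv; time 5.0 s; all but fresh partner at the start; fresh partner goes in evenly over 2.50 s, the run ends at 5.0 s
- alpha: fresh partner 0.900 equiv; coupling partner 1.10 equiv; one stirred flow tank at steady state, fed with the mixture as stated, mean residence time 5.0 s
- theta: fresh partner 0.900 equiv; coupling partner 1.10 equiv; time 5.0 s; a closed flask charged with all of it at once and left for 5.0 s
- delta: fresh partner 0.900 equiv; coupling partner 1.10 equiv (fed, over 2.50 s); time 5.0 s; a stirred flask in which coupling partner is dosed at a steady rate over 2.50 s without added volume, worked up at 5.0 s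

    coupling partner + fresh partner → second intermediate (k1 = 67 M⁻¹ s⁻¹)
    starting material + coupling partner → open intermediate (k2 = 220 M⁻¹ s⁻¹)
    coupling partner → decomposed reagent (k3 = 0.073 s⁻¹)
    open intermediate + second intermediate → target (k4 = 37 M⁻¹ s⁻¹)
    starting material + protic impurity → quenched substrate (k5 = 170 M⁻¹ s⁻¹)
    second intermediate → side product (k6 = 0.046 s⁻¹)

- order of the set-ups by the amount of open intermediate at the outlet or at the end, in percent of the starting material put in, highest first (beta / alpha / theta / delta)
- amount of open intermediate at the outlet or at the end, in percent of the starting material put in, beta
- amount of open intermediate at the outlet or at the end, in percent of the starting material put in, alpha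
- amount of open intermediate at the outlet or at the end, in percent of the starting material put in, theta
- amount of open intermediate at the outlet or at the end, in percent of the starting material put in, delta

- the stated concentrations are those of everything mixed, before any reaction; amounts are the same in each set-up
- the feed brings no volume worth counting
- run time (beta): 5.0 s

**Following one molecule.** I followed one molecule of coupling partner through its fork in theta, as charged. It left with starting material at 0.440 s⁻¹, with fresh partner at 0.121 s⁻¹, or by decay at 0.073 s⁻¹. These I froze as pseudo-first-order rates. The open share, the first rate over their sum, stood at 69.4%.

**What matters.** Halving the open-route constant took the open share to 53.1%. Doubling the fresh-partner constant took it to 58.3%. Doubling decay took it to 62.2%. So I wanted those constants in that order. The protic impurity took starting material at 0.0680 s⁻¹, slower than coupling partner's 0.484 s⁻¹. Second intermediate's decay had a half-life of 15 s, longer than the run of 5.0 s, and it stood outside the fork. The target step, with second intermediate capped by the fresh partner charge, drained open intermediate at below 0.0666 s⁻¹, against 0.440 s⁻¹ for the open route.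

**The number.** I carried the selectivity factor, the open-route constant over the fresh-partner constant: 3.28. Call it S. The open share is S[starting material] over S[starting material] + [fresh partner] + decay constant/fresh-partner constant. At the start, theta gave 69.4%. Beta, at its own start with [fresh partner] at zero, gave 85.8%, more than theta. So I put beta above theta on these start shares, and I went no further.

**The forecast.** It gave beta > theta > delta > alpha, with beta 57%, alpha 39%, theta 54% and delta 49%. Its ground was that “whatever gives that step the most coupling partner early wins”. My reckoning gave no such yields.

**Tank and rest.** The simulation gave beta > theta > delta > alpha: beta 58.8%, theta 54.6%, delta 49.7%, alpha 39.1%. The forecast held. I put S on alpha's readings, 0.997 mM starting material and 1.44 mM fresh partner, and got a share of 56.4%. Coupling partner left at 0.389 s⁻¹, so the tank used 66.0% of it. That reckoned 41.0% open intermediate formed, and alpha held 39.1% at the outlet. Beta had not come to rest at 5.0 s, with 28.7% of its starting material left. After 50.0 s its open intermediate stood at 56.6%, down from 58.8%.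

All constants stand for no real mixture, and the outcome is calculated.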